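**Retrosynthetic overview**

1. Ring B, the 2,2-dimethyldihydropyran (O4'–CMe2–C2–C3–C3'=C4'), is closed last. It is made in one flask from the ring-A enol ether (C2=C3, silylated CMe2–O arm on C2) and quinolone B as its 3-diazo-2,4-dione. A carbenoid [3+2] addition gives a temporary cis-fused dihydrofuran ketal (bonds C3'–C3 and O4'–C2), which is then reductively transposed (hydride to C2, O4' moved from C2 to CMe2).
2. Enabling feature: C2 of ring A, the O–CH carbon shared by both pyran rings, lies between the ring-A oxygen O1 and the CMe2 carbon, and quinolone B is a C3'/O4' 1,3-C,O unit. At the ketal level C2 can hold O1 and O4' together, and the six-membered ring-A oxocarbenium (O1=C2) lets O4' be exchanged for hydride and passed to the neighbouring tertiary carbon.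
3. Ring A, with the C4 stereocentre, comes from a catalytic asymmetric Michael addition/hemiketalisation of 4-hydroxy-1-methylquinolin-2(1H)-one to an α'-hydroxy dienone, then dehydration. The dienone comes from 3-methylbut-2-enal and 3-hydroxy-3-methylbutan-2-one by aldol condensation.
4. Order of ring formation: both quinolone bicycles are purchased; ring A; the temporary dihydrofuran (formed and opened inside the key step); ring B last.

Key step: step 6

Remark: ring A is numbered O1, C2, C3, C4 as in 2H-pyrano[3,2-c]quinolin-5(6H)-one and primed locants belong to quinolone B; the sense of induction in step 2 is assigned from the square-planar chelate model and fixes the choice of ligand antipode.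

Step 1
Reactants: 1 3-methylbut-2-enal; 2 3-hydroxy-3-methylbutan-2-one
Product: 3 (4E)-2-hydroxy-2,7-dimethylocta-4,6-dien-3-one
Conditions: LiOH·H2O (0.3 equiv), 2 (2 equiv), MeOH/H2O 3:1, slow addition of 1, 20 °C
Reagents that add atoms: none
Why: Crossed aldol condensation (Claisen–Schmidt type) in which only the methyl group of 2 can enolise and dehydration gives the conjugated (E)-dienone as the thermodynamic alkene, as in condensations of enals with methyl ketones.

Step 2
Reactants: 3 (4E)-2-hydroxy-2,7-dimethylocta-4,6-dien-3-one; 4 4-hydroxy-1-methylquinolin-2(1H)-one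
Product: 5 (4S)-2-hydroxy-2-(2-hydroxypropan-2-yl)-6-methyl-4-(2-methylprop-1-en-1-yl)-2,3,4,6-tetrahydro-5H-pyrano[3,2-c]quinolin-5-one (hemiketal, both C2 epimers)
Conditions: Cu(OTf)2 (10 mol %), (R,R)-tBu-box [2,2'-(propane-2,2-diyl)bis((4R)-4-tert-butyl-4,5-dihydrooxazole)] (11 mol %), THF, 0 → 20 °C
Reagents that add atoms: none
Why: Chiral Lewis acid catalysed Michael addition/hemiketalisation in which the α'-hydroxy ketone chelates divalent copper in a square-planar complex with the enone held s-cis, the tert-butyl group of the ligand blocks one face of the β-carbon so that C3 of 4 should add to the open Re face (1,4 and not 1,6, the δ-carbon being fully substituted) and set C4 as S, after which the enol oxygen closes on the ketone (6-exo-trig).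

Step 3
Reactants: 5 the hemiketal
Product: 6 (4R)-2-(2-hydroxypropan-2-yl)-6-methyl-4-(2-methylprop-1-en-1-yl)-4,6-dihydro-5H-pyrano[3,2-c]quinolin-5-one
Conditions: PPTS (10 mol %), 4 Å MS, toluene, 80 °C
Reagents that add atoms: none
Why: Acid-catalysed dehydration of a cyclic hemiketal to the enol ether (E1 through the ring oxocarbenium with loss of H-3, the only available β-hydrogen), the tertiary alcohol staying un-ionised because its cation would sit next to the oxygen-bearing carbon; C4 is untouched (the descriptor changes from S to R only through the priority rules).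

Step 4
Reactants: 6 the enol ether alcohol
Product: 7 (4R)-6-methyl-4-(2-methylprop-1-en-1-yl)-2-{2-[(triethylsilyl)oxy]propan-2-yl}-4,6-dihydro-5H-pyrano[3,2-c]quinolin-5-one
Conditions: Et3SiOTf (1.3 equiv), 2,6-lutidine (2 equiv), CH2Cl2, −78 → 0 °C
Reagents that add atoms: triethylsilyl trifluoromethanesulfonate, CC[Si](CC)(CC)OS(=O)(=O)C(F)(F)F
Why: Silylation of a hindered tertiary alcohol with a silyl triflate under buffered conditions, which removes the O–H bond that would intercept the carbenoid in step 6 and turns the hydroxyl into a latent leaving group for the final ring closure.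

Step 5
Reactants: 4 4-hydroxy-1-methylquinolin-2(1H)-one
Product: 8 3-diazo-1-methylquinoline-2,4(1H,3H)-dione
Conditions: 4-acetamidobenzenesulfonyl azide (1.1 equiv), Et3N (1.5 equiv), MeCN, 0 → 20 °C
Reagents that add atoms: 4-acetamidobenzenesulfonyl azide, CC(=O)Nc1ccc(cc1)S(=O)(=O)N=[N+]=[N-]
Why: Regitz diazo transfer to C3 of the cyclic 1,3-dicarbonyl (as its ammonium enolate), the standard entry to 3-diazoquinoline-2,4-diones.

Step 6
Reactants: 7 the silylated ring-A enol ether; 8 3-diazo-1-methylquinoline-2,4(1H,3H)-dione
Product: 11 CNP0107253.2 (the (2S,3S,4R) cis-fused bis(pyrano[3,2-c]quinolinone) target), via dihydrofuran ketal 9 (not isolated), via ring-opened bis(triethylsilyl) ether 10 (not isolated)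
Conditions: Rh2(OAc)4 (2 mol %), PhF, 70 °C, slow addition of 8 (1.3 equiv); then CH2Cl2, −40 °C, Et3SiH (1.2 equiv), Et3SiOTf (0.3 equiv), 2,6-di-tert-butyl-4-methylpyridine (0.3 equiv), −40 → 0 °C
Reagents that add atoms: none
Why: Proposed new method: Rh2(OAc)4 converts 8 into an electrophilic carbenoid whose C3' adds to the nucleophilic C3 of enol ether 7 on the face anti to the pseudoaxial 2-methylprop-1-enyl group at C4, and the enolate oxygen then closes on the C2 oxocarbenium (5-exo-trig) to the cis-fused dihydrofuran ketal 9; this half is the known formal [3+2] addition of cyclic 2-diazo-1,3-dicarbonyls to enol ethers. Et3SiOTf then ionises the ketal at the furan C2–O4' bond (axial on ring A and antiperiplanar to a lone pair of O1, releasing the strained five-membered ring and leaving the six-membered oxocarbenium), and Et3SiH delivers hydride to C2 anti to the quinolonyl group on C3 to give 10, the closest known reaction being the silane reduction of 2-alkoxy- and 2-hydroxychromans and of bicyclic ketals. On warming, the silyl triflate ionises the tertiary silyl ether and the silylated O4' captures the tertiary cation (6-exo-tet in the SN1 sense), which closes ring B, releases (Et3Si)2O and regenerates Et3SiOTf; the net change from 9 is a reductive 1,2-shift of O4' from C2 to the CMe2 carbon, a five- to six-membered ring expansion. C3 (S) is controlled by the C4 stereocentre in the carbenoid addition and C2 (S) by C3 in the hydride transfer, and because hydride enters trans to the aryl group the CMe2 arm and the aryl group end up cis, as the cis fusion of ring B requires. The step needs chemoselection for the enol ether over the trisubstituted side-chain alkene (secured by the far higher nucleophilicity of the enol ether toward a diacyl carbenoid and by the absence of O–H bonds), ketal cleavage on the furan side (angular and linear furo-ketal isomers both funnel into the same ring-A oxocarbenium), and oxygen capture of the tertiary cation before hydride shift or reduction (secured by the 1,5-placed silyl enol ether, the small excess of silane and a hindered pyridine that keeps the medium aprotic so the side-chain alkene is not protonated); closure through O4' gives the N-methyl-2-quinolone form, as in acid cyclisations of 3-(3-methylbut-2-enyl)-4-hydroxy-1-methylquinolin-2-ones.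

**Compound list**

1 | 3-methylbut-2-enal | CC(C)=CC=O | starting material
2 | 3-hydroxy-3-methylbutan-2-one | CC(=O)C(C)(C)O | starting material
3 | (4E)-2-hydroxy-2,7-dimethylocta-4,6-dien-3-one | CC(C)=C/C=C/C(=O)C(C)(C)O | intermediate
4 | 4-hydroxy-1-methylquinolin-2(1H)-one | Cn1c(=O)cc(O)c2ccccc12 | starting material
5 | (4S)-2-hydroxy-2-(2-hydroxypropan-2-yl)-6-methyl-4-(2-methylprop-1-en-1-yl)-2,3,4,6-tetrahydro-5H-pyrano[3,2-c]quinolin-5-one (C2 epimers) | CC(C)=C[C@H]1c2c(c3ccccc3n(C)c2=O)OC(O)(C(C)(C)O)C1 | intermediate
6 | (4R)-2-(2-hydroxypropan-2-yl)-6-methyl-4-(2-methylprop-1-en-1-yl)-4,6-dihydro-5H-pyrano[3,2-c]quinolin-5-one | CC(C)=C[C@H]1c2c(c3ccccc3n(C)c2=O)OC(C(C)(C)O)=C1 | intermediate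
7 | (4R)-6-methyl-4-(2-methylprop-1-en-1-yl)-2-{2-[(triethylsilyl)oxy]propan-2-yl}-4,6-dihydro-5H-pyrano[3,2-c]quinolin-5-one | CC(C)=C[C@H]1c2c(c3ccccc3n(C)c2=O)OC(C(C)(C)O[Si](CC)(CC)CC)=C1 | intermediate
8 | 3-diazo-1-methylquinoline-2,4(1H,3H)-dione | CN1C(=O)C(=[N+]=[N-])C(=O)c2ccccc12 | intermediate
9 | cis-fused dihydrofuran ketal, (2R,3S,4R) in ring-A numbering: C2 of the 6-methyl-4-(2-methylprop-1-en-1-yl)-3,4-dihydro-2H-pyrano[3,2-c]quinolin-5(6H)-one carries the 2-[(triethylsilyl)oxy]propan-2-yl group and O4' of a 1-methyl-2-oxoquinoline unit, whose C3' is bonded to C3 | CC(C)=C[C@H]1c2c(c3ccccc3n(C)c2=O)O[C@@]2(C(C)(C)O[Si](CC)(CC)CC)[C@@H]1c1c(c3ccccc3n(C)c1=O)O2 | intermediate (not isolated)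
10 | (2S,3S,4R)-6-methyl-4-(2-methylprop-1-en-1-yl)-3-{1-methyl-2-oxo-4-[(triethylsilyl)oxy]-1,2-dihydroquinolin-3-yl}-2-{2-[(triethylsilyl)oxy]propan-2-yl}-2,3,4,6-tetrahydro-5H-pyrano[3,2-c]quinolin-5-one | CC(C)=C[C@H]1c2c(c3ccccc3n(C)c2=O)O[C@H](C(C)(C)O[Si](CC)(CC)CC)[C@@H]1c1c(O[Si](CC)(CC)CC)c3ccccc3n(C)c1=O | intermediate (not isolated)
11 | CNP0107253.2, (2S,3S,4R) in ring-A numbering: 6-methyl-4-(2-methylprop-1-en-1-yl)-3,4-dihydro-2H-pyrano[3,2-c]quinolin-5(6H)-one whose C2–C3 bond is cis-fused to C3–C4 of a 2,2,6-trimethyl-3,4-dihydro-2H-pyrano[3,2-c]quinolin-5(6H)-one (ring B), H-3 and H-4 trans | CC(C)=C[C@H]1c2c(c3ccccc3n(C)c2=O)O[C@H]2[C@@H]1c1c(c3ccccc3n(C)c1=O)OC2(C)C | target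

**Step count and risks**

Total step count: 6. Longest linear sequence: 5 (steps 1, 2, 3, 4, 6).

Steps most likely to fail:

1. Step 6. The ketal may ionise on the ring-A side instead of the furan side (which opens ring A), hydride may reach C2 from the wrong face, or the tertiary cation may undergo 1,2-hydride shift or reduction before oxygen capture. The fallback sets out from 6 and 4 and comes back at 11; it closes ring B through the C3–C3' bond by a radical instead of through O–CMe2 by a cation. Bromination of 4 (NBS, MeCN, 20 °C) should give 3-bromo-4-hydroxy-1-methylquinolin-2(1H)-one F1, and POCl3 (90 °C) should convert it into 3-bromo-4-chloro-1-methylquinolin-2(1H)-one F2. The potassium alkoxide of 6 (KN(SiMe3)2, THF, −78 → 40 °C) should displace the chloride of F2 by addition–elimination (SNAr) to give (4R)-2-{2-[(3-bromo-1-methyl-2-oxo-1,2-dihydroquinolin-4-yl)oxy]propan-2-yl}-6-methyl-4-(2-methylprop-1-en-1-yl)-4,6-dihydro-5H-pyrano[3,2-c]quinolin-5-one F3. Bu3SnH/AIBN (toluene, 90 °C, slow addition) should then generate the C3' aryl radical, which cyclises 6-endo onto C3 of the enol ether anti to the C4 substituent. The resulting α-oxy radical at C2 should take hydrogen from the stannane on the convex face to give 11; the trans-fused isomer is the stereochemical risk of this variant, and the hindered SNAr is its weak point.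

2. Step 2. The acidic quinolone may compete with the dienone for the copper centre, so that the two-point chelate and with it the enantio- and regiocontrol are lost. The fallback sets out from 1 and 4 and comes back at 6; it uses hydrogen-bond catalysis on a more electrophilic acceptor and installs the gem-dimethyl carbinol late. Wittig olefination of 1 with Ph3P=CHC(O)CO2Me should give methyl (3E)-6-methyl-2-oxohepta-3,5-dienoate F4. A cinchona-derived bifunctional squaramide (antipode chosen for 4S) should catalyse Michael addition/hemiketalisation of 4 to methyl (4S)-2-hydroxy-6-methyl-4-(2-methylprop-1-en-1-yl)-5-oxo-3,4,5,6-tetrahydro-2H-pyrano[3,2-c]quinoline-2-carboxylate F5. Dehydration (PPTS, 4 Å MS) should give methyl (4R)-6-methyl-4-(2-methylprop-1-en-1-yl)-5-oxo-5,6-dihydro-4H-pyrano[3,2-c]quinoline-2-carboxylate F6, and MeMgBr (2.2 equiv, THF, −78 → 0 °C) should convert the ester into the tertiary alcohol 6.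

3. Step 3. Under acid the tertiary allylic alcohol of the product may ionise (elimination to the isopropenyl diene), or the reaction may stall at the hemiketal/open-chain equilibrium. The fallback sets out from 5 and comes back at 7, skipping 6; it eliminates under basic silylating conditions instead of acid. Et3SiOTf (2.5 equiv)/Et3N (CH2Cl2, −78 → 20 °C) should silylate both hydroxyls to (4S)-6-methyl-4-(2-methylprop-1-en-1-yl)-2-[(triethylsilyl)oxy]-2-{2-[(triethylsilyl)oxy]propan-2-yl}-2,3,4,6-tetrahydro-5H-pyrano[3,2-c]quinolin-5-one F7. The same silyl triflate/amine pair should then eliminate the ketal silyloxy group (oxocarbenium formation, deprotonation at C3 by the amine), the known conversion of ketals into enol ethers, to give 7 directly.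

**Further compounds**

F1 | step 6 | 3-bromo-4-hydroxy-1-methylquinolin-2(1H)-one | Cn1c(=O)c(Br)c(O)c2ccccc12
F2 | step 6 | 3-bromo-4-chloro-1-methylquinolin-2(1H)-one | Cn1c(=O)c(Br)c(Cl)c2ccccc12
F3 | step 6 | (4R)-2-{2-[(3-bromo-1-methyl-2-oxo-1,2-dihydroquinolin-4-yl)oxy]propan-2-yl}-6-methyl-4-(2-methylprop-1-en-1-yl)-4,6-dihydro-5H-pyrano[3,2-c]quinolin-5-one | CC(C)=C[C@H]1c2c(c3ccccc3n(C)c2=O)OC(C(C)(C)Oc2c(Br)c(=O)n(C)c3ccccc23)=C1
F4 | step 2 | methyl (3E)-6-methyl-2-oxohepta-3,5-dienoate | CC(C)=C/C=C/C(=O)C(=O)OC
F5 | step 2 | methyl (4S)-2-hydroxy-6-methyl-4-(2-methylprop-1-en-1-yl)-5-oxo-3,4,5,6-tetrahydro-2H-pyrano[3,2-c]quinoline-2-carboxylate | CC(C)=C[C@H]1c2c(c3ccccc3n(C)c2=O)OC(O)(C(=O)OC)C1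
F6 | step 2 | methyl (4R)-6-methyl-4-(2-methylprop-1-en-1-yl)-5-oxo-5,6-dihydro-4H-pyrano[3,2-c]quinoline-2-carboxylate | CC(C)=C[C@H]1c2c(c3ccccc3n(C)c2=O)OC(C(=O)OC)=C1
F7 | step 3 | (4S)-6-methyl-4-(2-methylprop-1-en-1-yl)-2-[(triethylsilyl)oxy]-2-{2-[(triethylsilyl)oxy]propan-2-yl}-2,3,4,6-tetrahydro-5H-pyrano[3,2-c]quinolin-5-one | CC(C)=C[C@H]1c2c(c3ccccc3n(C)c2=O)OC(O[Si](CC)(CC)CC)(C(C)(C)O[Si](CC)(CC)CC)C1
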